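**Retrosynthetic overview**
1. Target 14 ⇐ TES ether 13 ⇐ saturated-ring ketone 10: the C10 bromine and the C10=C11 double bond are installed last, by enolate chemistry only (α-bromination, then selenoxide dehydrogenation).
2. The only ring (C8–C12) is formed once, from acyclic enynone–ketone 8, by a new enantioselective Cu–H reductive aldol cyclisation that makes the C8–C12 bond and sets both C12 and the 7Z exocyclic alkene.
3. 8 ⇐ lactone 6 (C9–C20, 14Z already present) + enyne ester 5 (C1–C8, 5E already present), by acetylide opening of the lactone and oxidation.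
4. 5 ⇐ methyl hex-5-ynoate by hydrozirconation/iodination and Sonogashira coupling.

**Assumptions (one line each)**
- The SMILES is read as methyl (5E,7Z,12R,14Z)-10-bromo-12-hydroxy-9-oxoprosta-5,7,10,14-tetraenoate; prostanoid numbering is used throughout (C1 = ester carbon, ring = C8–C12).
- Lactone 6 is bought as the racemic Z flavour ingredient (cis-6-dodecen-4-olide, FEMA 3780); its stereocentre is destroyed in step 5.
- The sense of induction in the new step 6 cannot be predicted with certainty; the ligand enantiomer that gives the drawn configuration is to be established on the first run.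
- In 9 and 10 the drawn C12 centre carries the CIP label S only because C13 outranks the saturated C11; the spatial arrangement is that of the target (12R) throughout.

---

**Step 1**
Reactants: 1, methyl hex-5-ynoate
Product: 2, methyl (5E)-6-iodohex-5-enoate
Conditions: Cp2Zr(H)Cl (1.1 equiv), THF, rt, 30 min; then I2, 0 °C
Reagents that add atoms: iodine, II
Why: Syn hydrozirconation of the terminal alkyne puts Zr on the terminal carbon and iodinolysis goes with retention, giving only the E-vinyl iodide (Schwartz hydrozirconation–iodination); the methyl ester tolerates a slight excess of reagent for a short time.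

**Step 2**
Reactants: 2, methyl (5E)-6-iodohex-5-enoate; 3, ethynyltrimethylsilane
Product: 4, methyl (5E)-8-(trimethylsilyl)oct-5-en-7-ynoate
Conditions: PdCl2(PPh3)2 (2 mol %), CuI (4 mol %), Et3N, THF, rt
Reagents that add atoms: none (all heavy atoms come from 2 and 3)
Why: Sonogashira coupling is stereoretentive at the vinyl iodide, so the 5E geometry is carried through.

**Step 3**
Reactants: 4, methyl (5E)-8-(trimethylsilyl)oct-5-en-7-ynoate
Product: 5, methyl (5E)-oct-5-en-7-ynoate
Conditions: K2CO3, MeOH, 0 °C → rt
Reagents that add atoms: none
Why: Methanolysis of the alkynyl–silicon bond (protodesilylation) is fast, and methoxide cannot change a methyl ester.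

**Step 4**
Reactants: 5, methyl (5E)-oct-5-en-7-ynoate; 6, (Z)-6-dodecen-4-olide [5-[(2Z)-oct-2-en-1-yl]dihydrofuran-2(3H)-one], racemic
Product: 7, methyl (5E,14Z)-12-hydroxy-9-oxoicosa-5,14-dien-7-ynoate (racemic at C12; in equilibrium with its cyclic hemiketal)
Conditions: 5, LiHMDS (1.0 equiv), THF, −78 °C; BF3·OEt2; then 6, −78 °C; NH4Cl quench
Reagents that add atoms: none
Why: The enyne C–H is removed selectively over ester α-H at −78 °C, and the BF3-activated γ-lactone takes up one alkynyl group because the tetrahedral intermediate survives until work-up (alkynyllithium opening of a lactone to a γ-hydroxy ynone).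

**Step 5**
Reactants: 7, methyl (5E,14Z)-12-hydroxy-9-oxoicosa-5,14-dien-7-ynoate
Product: 8, methyl (5E,14Z)-9,12-dioxoicosa-5,14-dien-7-ynoate
Conditions: Dess–Martin periodinane, NaHCO3, CH2Cl2, 0 °C → rt; used at once
Reagents that add atoms: none
Why: Buffered Dess–Martin oxidation converts the secondary alcohol (through the open form) to the ketone without base, so the skipped Z-alkene next to the new ketone is not isomerised and the ynone is untouched.

**Step 6 (key step, new)**
Reactants: 8, methyl (5E,14Z)-9,12-dioxoicosa-5,14-dien-7-ynoate
Product: 9, methyl (5E,7Z,12S,14Z)-12-hydroxy-9-oxoprosta-5,7,14-trienoate [= methyl (5E,7Z)-7-[(2S)-2-hydroxy-2-[(2Z)-oct-2-en-1-yl]-5-oxocyclopentylidene]hept-5-enoate]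
Conditions: Cu(OAc)2·H2O (5 mol %), DM-SEGPHOS (5.5 mol %, the enantiomer that gives the 12S alcohol), (Me2HSi)2O (0.6 equiv), toluene/THF, −40 → −20 °C, dark; then NH4F, MeOH
Reagents that add atoms: none (only hydride from the silane)
Why: Proposed new method: ligand-bound Cu–H adds syn and 1,4 to the ynone, the most electrophilic site, putting H on C7 and Cu on C8 (a Z-α-cuprio enone/copper allenolate), and this adds in-plane through a five-membered transition state to the C12 ketone inside the chiral bisphosphine pocket, which sets C12 enantioselectively and leaves H7 and C12 cis (so C6 is cis to C9=O, i.e. 7Z, under kinetic control with no E1cB pathway to scramble it), with Cu–O/Si–H metathesis turning the catalyst over; the closest known reaction types are the Stryker-type Cu–H reductive aldol cyclisation of alkynones onto ketones and the ligand-controlled enantioselective Cu–H reductive aldol cyclisation of keto-enoates, and what is new is the conjugated enynone donor, the 5-ring closure through the ynone carbonyl, and the simultaneous control of the carbinol centre and the exocyclic alkene geometry.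

**Step 7**
Reactants: 9
Product: 10, methyl (5E,7Z,12S,14Z)-9-oxo-12-(triethylsilyloxy)prosta-5,7,14-trienoate
Conditions: TESOTf (1.3 equiv), 2,6-lutidine, CH2Cl2, −78 °C
Reagents that add atoms: triethylsilyl triflate, CC[Si](CC)(CC)OS(=O)(=O)C(F)(F)F
Why: Silyl triflate/lutidine silylates the hindered tertiary alcohol cleanly at low temperature, masking the OH for the following enolate steps.

**Step 8**
Reactants: 10
Product: 11, methyl (5E,7Z,12R,14Z)-10-bromo-9-oxo-12-(triethylsilyloxy)prosta-5,7,14-trienoate (mixture of C10 epimers)
Conditions: LiHMDS (1.1 equiv), TMSCl, THF, −78 °C; then NBS, THF, −78 °C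
Reagents that add atoms: N-bromosuccinimide, O=C1CCC(=O)N1Br
Why: C10 is the only enolisable α-position (C8 has no H), and the resulting silyl dienol ether is brominated at C10 by NBS at −78 °C far faster than the isolated Z-alkene or the electron-poor dienone (α-bromination via a silyl enol ether).

**Step 9**
Reactants: 11
Product: 12, methyl (5E,7Z,12R,14Z)-10-bromo-9-oxo-10-(phenylselanyl)-12-(triethylsilyloxy)prosta-5,7,14-trienoate (C10 epimers)
Conditions: LiHMDS (1.1 equiv), THF, −78 °C; then PhSeCl, −78 °C
Reagents that add atoms: phenylselenenyl chloride, Cl[Se]c1ccccc1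
Why: The remaining, more acidic C10–H is removed at −78 °C and the bromo-enolate is selenenylated on carbon (α-selenenylation of a ketone enolate); doing Br before Se avoids exposing a selenide to electrophilic bromine.

**Step 10**
Reactants: 12
Product: 13, methyl (5E,7Z,12R,14Z)-10-bromo-9-oxo-12-(triethylsilyloxy)prosta-5,7,10,14-tetraenoate
Conditions: mCPBA (1.05 equiv), CH2Cl2, −78 °C; then i-Pr2NH, −78 → 0 °C, dark
Reagents that add atoms: none
Why: Selenium is oxidised much faster than any alkene at −78 °C, and the selenoxide can only syn-eliminate towards C11–H, giving the 2-bromo-enone with Br retained on C10 (selenoxide elimination of an α-halo-α-seleno ketone).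

**Step 11**
Reactants: 13
Product: 14, bromoclavulone III, methyl (5E,7Z,12R,14Z)-10-bromo-12-hydroxy-9-oxoprosta-5,7,10,14-tetraenoate
Conditions: HF·pyridine, pyridine/THF, 0 °C → rt, dark
Reagents that add atoms: none
Why: Buffered HF cleaves the tertiary TES ether under mildly acidic, non-nucleophilic conditions that do not add to or isomerise the cross-conjugated bromodienone.

---

**Compound list**
1 | methyl hex-5-ynoate | C#CCCCC(=O)OC | starting material
2 | methyl (5E)-6-iodohex-5-enoate | I/C=C/CCCC(=O)OC | intermediate
3 | ethynyltrimethylsilane | C#C[Si](C)(C)C | starting material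
4 | methyl (5E)-8-(trimethylsilyl)oct-5-en-7-ynoate | C[Si](C)(C)C#C/C=C/CCCC(=O)OC | intermediate
5 | methyl (5E)-oct-5-en-7-ynoate | C#C/C=C/CCCC(=O)OC | intermediate
6 | (Z)-6-dodecen-4-olide, racemic | CCCCC/C=C\CC1CCC(=O)O1 | starting material
7 | methyl (5E,14Z)-12-hydroxy-9-oxoicosa-5,14-dien-7-ynoate, racemic | CCCCC/C=C\CC(O)CCC(=O)C#C/C=C/CCCC(=O)OC | intermediate
8 | methyl (5E,14Z)-9,12-dioxoicosa-5,14-dien-7-ynoate | CCCCC/C=C\CC(=O)CCC(=O)C#C/C=C/CCCC(=O)OC | intermediate
9 | methyl (5E,7Z,12S,14Z)-12-hydroxy-9-oxoprosta-5,7,14-trienoate | CCCCC/C=C\C[C@@]1(O)CCC(=O)/C1=C\C=C\CCCC(=O)OC | intermediate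
10 | methyl (5E,7Z,12S,14Z)-9-oxo-12-(triethylsilyloxy)prosta-5,7,14-trienoate | CCCCC/C=C\C[C@@]1(O[Si](CC)(CC)CC)CCC(=O)/C1=C\C=C\CCCC(=O)OC | intermediate
11 | methyl (5E,7Z,12R,14Z)-10-bromo-9-oxo-12-(triethylsilyloxy)prosta-5,7,14-trienoate, C10 epimers | CCCCC/C=C\C[C@@]1(O[Si](CC)(CC)CC)CC(Br)C(=O)/C1=C\C=C\CCCC(=O)OC | intermediate
12 | methyl (5E,7Z,12R,14Z)-10-bromo-9-oxo-10-(phenylselanyl)-12-(triethylsilyloxy)prosta-5,7,14-trienoate, C10 epimers | CCCCC/C=C\C[C@@]1(O[Si](CC)(CC)CC)CC(Br)([Se]c2ccccc2)C(=O)/C1=C\C=C\CCCC(=O)OC | intermediate
13 | methyl (5E,7Z,12R,14Z)-10-bromo-9-oxo-12-(triethylsilyloxy)prosta-5,7,10,14-tetraenoate | CCCCC/C=C\C[C@@]1(O[Si](CC)(CC)CC)C=C(Br)C(=O)/C1=C\C=C\CCCC(=O)OC | intermediate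
14 | bromoclavulone III, methyl (5E,7Z,12R,14Z)-10-bromo-12-hydroxy-9-oxoprosta-5,7,10,14-tetraenoate | CCCCC/C=C\C[C@@]1(O)C=C(Br)C(=O)/C1=C\C=C\CCCC(=O)OC | target

---

**Total step count:** 11
**Longest linear sequence:** 11 steps (1 → 14); 8 steps from lactone 6.

**Three steps most likely to fail, with fallbacks**
1. Step 6 (proposed new Cu–H reductive aldol cyclisation). The risks are 1,2-reduction of a ketone, over-reduction of the product dienone, slow 5-ring closure and low ee. Fallback (known chemistry, different approach): make the ring first and form the C7=C8 bond by the established aldol-condensation route of this family. That is, treat the lithium enolate of (S)-2-bromo-4-[(Z)-oct-2-enyl]-4-(silyloxy)cyclopent-2-enone with methyl (E)-7-oxohept-5-enoate, dehydrate with MsCl/Et3N, separate 7Z from 7E by chromatography and recycle 7E by photo-equilibration. The enone would come from propargyl-type addition to cyclopent-4-ene-1,3-dione mono-ketal, Lindlar reduction, hydrolysis, resolution, then epoxidation and HBr.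
2. Step 9 (selenenylation of the α-bromo enolate, which sets up the dehydrogenation in step 10). The risks are decomposition of the bromo-enolate or poor C-selenenylation at a carbon already bearing Br. Fallback: reverse the logic and make the double bond before the C–Br bond. Saegusa–Ito oxidation of the TMS enol ether of 10 gives the cross-conjugated cyclopentenone; nucleophilic epoxidation of the ring enone (t-BuOOH/DBU), bromide opening (LiBr/AcOH) and dehydration (MsCl/Et3N) then give the 2-bromo-enone by the classical epoxy-ketone route.
3. Step 4 (alkynyllithium opening of lactone 6 with a methyl ester present in 5). The risks are ester enolisation/Claisen condensation, double addition, or the product staying locked as the hemiketal. Fallback: switch to a Weinreb ketone synthesis. Open 6 with Me(MeO)NH·HCl/AlMe3 to the γ-hydroxy Weinreb amide, protect it as the TES ether, acylate the alkynylmagnesium derivative of 5 (i-PrMgCl·LiCl), then remove TES and oxidise to 8.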